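**Retrosynthetic overview**
1. The plan rests on ring A', a benzene with a 1,2,4,5 pattern: cinnamoyl C=O on C1', OH on C2', OH on C4', O-aryl on C5', H on C3' and C6'. C2'–C3'–C4'–C5' is the carbon chain of a 4-aryloxyacetoacetate, and C6'–C1' is the triple bond of a terminal ynone.
2. The last cuts are the five MOM ethers and then the Cβ–C(ring B) bond of the ring A enone (Heck). This leads to a ring B aryl iodide and 2,4-bis(methoxymethoxy)phenyl vinyl ketone.
3. The key cut breaks C5'–C6' and C1'–C2' ([4+2] cycloaddition–aromatisation). It leads to 4-(4-iodophenoxy)-1-methoxy-1,3-bis(trimethylsilyloxy)butadiene and (E)-1-[4-(methoxymethoxy)phenyl]pent-1-en-4-yn-3-one.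
4. The diene comes from methyl 4-chloroacetoacetate and 4-iodophenol (etherification, two silylations). The ynone comes from p-coumaric acid (Weinreb amide, MOM ether, ethynyl Grignard). The vinyl ketone comes from 2,4-dihydroxybenzaldehyde.
5. Ring order: rings A, B and B' are bought as benzene rings. Ring A' is the only ring that is made, in step 7.

Key step: step 7

Assumption: the target has no stereocentre, so the only stereochemical task is the E geometry of the two enones. Rings A/B denote the chalcone unit with the unsubstituted resorcinol ring, and rings A'/B' the unit whose resorcinol ring bears the diaryl ether oxygen on C5'.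

**Step 1**
Reactants: 1 methyl 4-chloroacetoacetate; 2 4-iodophenol
Product: 3 methyl 4-(4-iodophenoxy)-3-oxobutanoate
Conditions: 2, NaH (2.2 equiv), THF, 0 °C; then 1, 0 °C → 50 °C; cold 1 M HCl work-up
Reagents that add atoms: none
Why: Williamson-type SN2 displacement of the primary chloride by the phenoxide, in which the second equivalent of NaH holds the β-keto ester as its enolate to suppress self-condensation and the aryl iodide is inert.

**Step 2**
Reactants: 3 methyl 4-(4-iodophenoxy)-3-oxobutanoate
Product: 4 methyl 4-(4-iodophenoxy)-3-(trimethylsilyloxy)but-2-enoate (E/Z mixture)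
Conditions: Me3SiCl (1.5 equiv), Et3N (1.6 equiv), toluene, rt; filtration under argon
Reagents that add atoms: chlorotrimethylsilane, C[Si](C)(C)Cl
Why: Soft enolisation and O-silylation of the β-keto ester (silyl enol ether formation) gives the conjugated 3-silyloxy enoate, whose double-bond geometry does not matter because that bond becomes the central single bond of the diene.

**Step 3**
Reactants: 4 methyl 4-(4-iodophenoxy)-3-(trimethylsilyloxy)but-2-enoate
Product: 6 (1Z,3Z)-4-(4-iodophenoxy)-1-methoxy-1,3-bis(trimethylsilyloxy)buta-1,3-diene, via lithium dienolate 5 (not isolated)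
Conditions: LiN(i-Pr)2 (1.1 equiv), THF, −78 °C; Me3SiCl (1.4 equiv), −78 °C → rt; hexane, filtration under argon, used crude
Reagents that add atoms: chlorotrimethylsilane, C[Si](C)(C)Cl
Why: Kinetic γ-deprotonation of the vinylogous ester and O-silylation of the dienolate is the standard route to 1-alkoxy-1,3-bis(silyloxy)butadienes; the activated OCH2 proton goes far faster at −78 °C than any attack of the amide on the iodoarene, and the aryloxy group should settle trans to C2 (outward), as the cycloaddition needs.

**Step 4**
Reactants: 7 p-coumaric acid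
Product: 8 (E)-3-(4-hydroxyphenyl)-N-methoxy-N-methylprop-2-enamide
Conditions: MeNH(OMe)·HCl (1.2 equiv), EDC·HCl (1.2 equiv), HOBt, i-Pr2NEt (2.5 equiv), DMF, 0 °C → rt
Reagents that add atoms: N,O-dimethylhydroxylamine hydrochloride, CNOC.Cl
Why: Carbodiimide/HOBt amide coupling, in which the free amine outruns the much less nucleophilic phenol for the active ester, so the acid needs no prior protection and the E double bond is untouched.

**Step 5**
Reactants: 8 (E)-3-(4-hydroxyphenyl)-N-methoxy-N-methylprop-2-enamide
Product: 9 (E)-N-methoxy-3-[4-(methoxymethoxy)phenyl]-N-methylprop-2-enamide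
Conditions: MOMCl (1.5 equiv), i-Pr2NEt (2 equiv), CH2Cl2, 0 °C → rt
Reagents that add atoms: chloromethyl methyl ether, COCCl
Why: Standard O-alkylation of a phenol with MOMCl and a hindered amine base, needed so that no acidic OH consumes the Grignard reagent in step 6 or the silyl diene in step 7.

**Step 6**
Reactants: 9 (E)-N-methoxy-3-[4-(methoxymethoxy)phenyl]-N-methylprop-2-enamide
Product: 11 (E)-1-[4-(methoxymethoxy)phenyl]pent-1-en-4-yn-3-one, via magnesium-chelated tetrahedral adduct 10 (not isolated)
Conditions: HC≡CMgBr (0.5 M in THF, 2 equiv), THF, −20 → 0 °C; inverse quench into ice-cold 1 M HCl/Et2O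
Reagents that add atoms: ethynylmagnesium bromide, C#C[Mg]Br
Why: Weinreb ketone synthesis: the chelated adduct 10 holds until the quench and so rules out over-addition, the hard acetylide adds 1,2 rather than 1,4, and the inverse quench into cold acid keeps the released N,O-dimethylhydroxylamine protonated so that it cannot add to the new ynone.

**Step 7**
Reactants: 6 (1Z,3Z)-4-(4-iodophenoxy)-1-methoxy-1,3-bis(trimethylsilyloxy)buta-1,3-diene; 11 (E)-1-[4-(methoxymethoxy)phenyl]pent-1-en-4-yn-3-one
Product: 14 (E)-1-[2,4-dihydroxy-5-(4-iodophenoxy)phenyl]-3-[4-(methoxymethoxy)phenyl]prop-2-en-1-one, via cyclohexadiene ketal cycloadduct 12 (not isolated), via bis-silyl ether of the chalcone 13 (not isolated)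
Conditions: 6 (1.6 equiv), 11 (1 equiv), BHT (trace), toluene, 0 °C → rt, then 60 °C, no Lewis acid; then THF, 0.5 M aq. HCl, 0 °C
Reagents that add atoms: none
Why: Diene 6 and ynone 11 combine in a normal-electron-demand but strongly asynchronous Diels–Alder reaction, in which diene C4 (the carbon bearing the aryloxy group) bonds first to the unsubstituted alkyne carbon (C5'–C6') and the ketene-acetal carbon C1 then joins the acyl-bearing alkyne carbon (C1'–C2'), so ring A' closes in one [4+2] event as the cyclohexa-1,4-diene ketal 12. The closest known reaction type is the cycloaddition–aromatisation of 1-alkoxy-1,3-bis(silyloxy)butadienes and related 1,1,3-trioxygenated dienes with acetylenic ketones and esters, which gives 2,4-dihydroxyaryl carbonyl compounds. 1,4-Loss of methanol from 12 (OMe from C2', H from C5') gives the aromatic bis-silyl ether 13, cold dilute acid then cleaves the two aryl O–Si bonds while the MOM ether stays, and both stereocentres of 12 vanish on aromatisation, so none needs control and none remains in 14. The required regioselectivity comes from the two oxygen donors on C1 and the one on C3, which together put the largest HOMO coefficient on C4 and outweigh the weaker, opposing 4-iodophenoxy donor, while the ynone LUMO is largest on its terminal carbon. Chemoselectivity for the alkyne over the β-aryl enone follows from the unhindered and more electrophilic terminal ynone, and omitting any Lewis acid avoids attack on the ketone carbonyl (a [3+3] closure to a salicylate). An excess of 6 is used because the released methanol protodesilylates part of it.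

**Step 8**
Reactants: 14 (E)-1-[2,4-dihydroxy-5-(4-iodophenoxy)phenyl]-3-[4-(methoxymethoxy)phenyl]prop-2-en-1-one
Product: 15 (E)-1-[5-(4-iodophenoxy)-2,4-bis(methoxymethoxy)phenyl]-3-[4-(methoxymethoxy)phenyl]prop-2-en-1-one
Conditions: NaH (2.6 equiv), MOMCl (3 equiv), THF–DMF, 0 °C → rt
Reagents that add atoms: chloromethyl methyl ether, COCCl
Why: Double Williamson-type O-alkylation, in which NaH is needed for the hydrogen-bonded 2'-OH and the open chalcone phenoxide rather than the flavanone is the stable form in strong aprotic base, so the enone survives.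

**Step 9**
Reactants: 16 2,4-dihydroxybenzaldehyde
Product: 17 2,4-bis(methoxymethoxy)benzaldehyde
Conditions: NaH (2.5 equiv), MOMCl (2.8 equiv), DMF, 0 °C → rt
Reagents that add atoms: chloromethyl methyl ether, COCCl
Why: Double Williamson-type O-alkylation with MOMCl, with NaH to make sure the hydrogen-bonded 2-OH reacts as well as the 4-OH.

**Step 10**
Reactants: 17 2,4-bis(methoxymethoxy)benzaldehyde
Product: 18 (±)-1-[2,4-bis(methoxymethoxy)phenyl]prop-2-en-1-ol
Conditions: CH2=CHMgBr (1.2 equiv), THF, −78 → 0 °C; sat. aq. NH4Cl
Reagents that add atoms: vinylmagnesium bromide, C=C[Mg]Br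
Why: Grignard 1,2-addition to the aldehyde, in which the new carbinol stereocentre forms without control (racemic) and is erased by the oxidation in step 11.

**Step 11**
Reactants: 18 (±)-1-[2,4-bis(methoxymethoxy)phenyl]prop-2-en-1-ol
Product: 19 1-[2,4-bis(methoxymethoxy)phenyl]prop-2-en-1-one
Conditions: activated MnO2 (15 equiv), CH2Cl2, rt; filtered, BHT (trace), used at once
Reagents that add atoms: none
Why: MnO2 oxidation of an alcohol that is both allylic and benzylic, under neutral conditions that spare the MOM groups and avoid acid-induced ionisation or 1,3-transposition of this electron-rich carbinol.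

**Step 12**
Reactants: 15 (E)-1-[5-(4-iodophenoxy)-2,4-bis(methoxymethoxy)phenyl]-3-[4-(methoxymethoxy)phenyl]prop-2-en-1-one; 19 1-[2,4-bis(methoxymethoxy)phenyl]prop-2-en-1-one
Product: 20 (E)-1-[2,4-bis(methoxymethoxy)phenyl]-3-{4-[2,4-bis(methoxymethoxy)-5-{(E)-3-[4-(methoxymethoxy)phenyl]prop-2-enoyl}phenoxy]phenyl}prop-2-en-1-one
Conditions: 19 (1.5 equiv), Pd(OAc)2 (5 mol %), n-Bu4NCl (1 equiv), NaHCO3 (2.5 equiv), BHT (trace), DMF, 60 °C
Reagents that add atoms: none
Why: Mizoroki–Heck reaction under ligand-free phase-transfer conditions: zerovalent palladium formed from Pd(OAc)2 inserts into the C–I bond, the aryl group adds to the unsubstituted terminus of the vinyl ketone and syn β-hydride elimination gives the E enone, while the 1,2-disubstituted enone already in 15 is too hindered to compete with the terminal alkene.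

**Step 13**
Reactants: 20 penta-MOM ether of the target
Product: 21 (E)-1-(2,4-dihydroxyphenyl)-3-{4-[2,4-dihydroxy-5-[(E)-3-(4-hydroxyphenyl)prop-2-enoyl]phenoxy]phenyl}prop-2-en-1-one
Conditions: 3 M aq. HCl, MeOH–THF, 50 °C, stopped as soon as the last MOM group is gone
Reagents that add atoms: none
Why: Acid-catalysed acetal exchange with methanol removes all five phenolic MOM groups, the usual last step of MOM-based chalcone syntheses, and moderate temperature and short contact should keep the two 2'-hydroxychalcone units from closing to flavanones and leave both E double bonds untouched.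

**Compound list**
1 | methyl 4-chloroacetoacetate | COC(=O)CC(=O)CCl | starting material
2 | 4-iodophenol | Oc1ccc(I)cc1 | starting material
3 | methyl 4-(4-iodophenoxy)-3-oxobutanoate | COC(=O)CC(=O)COc1ccc(I)cc1 | intermediate
4 | methyl 4-(4-iodophenoxy)-3-(trimethylsilyloxy)but-2-enoate, E/Z mixture | COC(=O)C=C(COc1ccc(I)cc1)O[Si](C)(C)C | intermediate
5 | lithium dienolate of 4, not isolated | [Li+].CO/C([O-])=C/C(O[Si](C)(C)C)=C/Oc1ccc(I)cc1 | intermediate
6 | (1Z,3Z)-4-(4-iodophenoxy)-1-methoxy-1,3-bis(trimethylsilyloxy)buta-1,3-diene | CO/C(O[Si](C)(C)C)=C/C(O[Si](C)(C)C)=C/Oc1ccc(I)cc1 | intermediate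
7 | p-coumaric acid | O=C(O)/C=C/c1ccc(O)cc1 | starting material
8 | (E)-3-(4-hydroxyphenyl)-N-methoxy-N-methylprop-2-enamide | CON(C)C(=O)/C=C/c1ccc(O)cc1 | intermediate
9 | (E)-N-methoxy-3-[4-(methoxymethoxy)phenyl]-N-methylprop-2-enamide | CON(C)C(=O)/C=C/c1ccc(OCOC)cc1 | intermediate
10 | bromomagnesium tetrahedral adduct of 9 and the acetylide, racemic, not isolated | C#CC(O[Mg]Br)(N(C)OC)/C=C/c1ccc(OCOC)cc1 | intermediate
11 | (E)-1-[4-(methoxymethoxy)phenyl]pent-1-en-4-yn-3-one | C#CC(=O)/C=C/c1ccc(OCOC)cc1 | intermediate
12 | cyclohexa-1,4-diene ketal cycloadduct, diastereomer mixture, not isolated | COC1(O[Si](C)(C)C)C=C(O[Si](C)(C)C)C(Oc2ccc(I)cc2)C=C1C(=O)/C=C/c3ccc(OCOC)cc3 | intermediate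
13 | (E)-1-[5-(4-iodophenoxy)-2,4-bis(trimethylsilyloxy)phenyl]-3-[4-(methoxymethoxy)phenyl]prop-2-en-1-one, not isolated | C[Si](C)(C)Oc1cc(O[Si](C)(C)C)c(Oc2ccc(I)cc2)cc1C(=O)/C=C/c3ccc(OCOC)cc3 | intermediate
14 | (E)-1-[2,4-dihydroxy-5-(4-iodophenoxy)phenyl]-3-[4-(methoxymethoxy)phenyl]prop-2-en-1-one | O=C(/C=C/c1ccc(OCOC)cc1)c1cc(Oc2ccc(I)cc2)c(O)cc1O | intermediate
15 | (E)-1-[5-(4-iodophenoxy)-2,4-bis(methoxymethoxy)phenyl]-3-[4-(methoxymethoxy)phenyl]prop-2-en-1-one | O=C(/C=C/c1ccc(OCOC)cc1)c1cc(Oc2ccc(I)cc2)c(OCOC)cc1OCOC | intermediate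
16 | 2,4-dihydroxybenzaldehyde | O=Cc1ccc(O)cc1O | starting material
17 | 2,4-bis(methoxymethoxy)benzaldehyde | O=Cc1ccc(OCOC)cc1OCOC | intermediate
18 | (±)-1-[2,4-bis(methoxymethoxy)phenyl]prop-2-en-1-ol | C=CC(O)c1ccc(OCOC)cc1OCOC | intermediate
19 | 1-[2,4-bis(methoxymethoxy)phenyl]prop-2-en-1-one | C=CC(=O)c1ccc(OCOC)cc1OCOC | intermediate
20 | penta-MOM ether of the target, both enones E | O=C(/C=C/c1ccc(Oc2cc(C(=O)/C=C/c3ccc(OCOC)cc3)c(OCOC)cc2OCOC)cc1)c1ccc(OCOC)cc1OCOC | intermediate
21 | EANPDB:ANAC_00012, both enones E | O=C(/C=C/c1ccc(Oc2cc(C(=O)/C=C/c3ccc(O)cc3)c(O)cc2O)cc1)c1ccc(O)cc1O | target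

**Step count:** 13 steps in total.
**Longest linear sequence:** 7 steps (1, 2, 3, 7, 8, 12, 13). The branch 4, 5, 6 is of equal length, and the branch 9, 10, 11 joins at step 12.

**Steps most likely to fail**

**Step 7.**
- What may go wrong: the first C–C bond may form without ring closure, because silyl transfer to the allenolate would stop the sequence at an open-chain Michael stage. Closure may also go to the ketone carbonyl, or the cross-conjugated enynone may oligomerise before the diene consumes it.
- Fallback: it sets out from 6 and comes back at 15. It keeps the benzannulation but moves the building of the ring B' enone to after ring A'.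
- Diene 6 is heated under the same Lewis-acid-free conditions with commercial but-3-yn-2-one, a small terminal ynone with no second acceptor.
- This gives the ketal cycloadduct F1. On the same cold acidic work-up F1 loses methanol and its silyl groups to give 1-[2,4-dihydroxy-5-(4-iodophenoxy)phenyl]ethanone F2.
- NaH and MOMCl convert F2 into 1-[5-(4-iodophenoxy)-2,4-bis(methoxymethoxy)phenyl]ethanone F3.
- A Claisen–Schmidt condensation of F3 with commercial 4-(methoxymethoxy)benzaldehyde (KOH, EtOH, rt) then gives 15.

**Step 12.**
- What may go wrong: the aryl vinyl ketone may be lost by base- or radical-induced oligomerisation faster than it is arylated. Palladium hydride may also reduce or isomerise the enones.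
- Fallback: it sets out from 15 and the stable allylic alcohol 18, so that 19 is no longer needed, and comes back at 20.
- A Heck arylation of 18 with 15 is run in the presence of a silver salt (Pd(OAc)2, AgOAc, DMF, rt to 50 °C).
- Halide abstraction should give a cationic arylpalladium species and suppress re-addition of palladium hydride. The double bond then stays conjugated with ring B and the carbinol is not isomerised to the saturated ketone.
- The product is the racemic (E)-1,3-diarylallyl alcohol F4, which MnO2 in CH2Cl2 oxidises to 20.

**Step 13.**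
- What may go wrong: cleavage of five acetals may be slow enough for acid-catalysed oxa-Michael closure of one or both 2'-hydroxychalcone units to compete.
- Fallback: it sets out from 20 and comes back at 21. It corrects ring closure afterwards rather than trying to avoid it.
- The deprotection is driven to completion in refluxing methanolic HCl without regard to cyclisation. This moves the material toward the doubly cyclised bis-flavanone F5, a diastereomer mixture together with partly cyclised isomers.
- Aqueous KOH in MeOH under argon at rt then opens the pyranone rings by E1cB retro-oxa-Michael reaction, because the chalcone polyphenoxide is the stable form in strong base.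
- Pouring into ice-cold dilute HCl with immediate extraction should return 21.

**Further compounds**
F1 | step 7 | 1-[3-(4-iodophenoxy)-6-methoxy-4,6-bis(trimethylsilyloxy)cyclohexa-1,4-dien-1-yl]ethanone, diastereomer mixture, not isolated | COC1(O[Si](C)(C)C)C=C(O[Si](C)(C)C)C(Oc2ccc(I)cc2)C=C1C(C)=O
F2 | step 7 | 1-[2,4-dihydroxy-5-(4-iodophenoxy)phenyl]ethanone | CC(=O)c1cc(Oc2ccc(I)cc2)c(O)cc1O
F3 | step 7 | 1-[5-(4-iodophenoxy)-2,4-bis(methoxymethoxy)phenyl]ethanone | CC(=O)c1cc(Oc2ccc(I)cc2)c(OCOC)cc1OCOC
F4 | step 12 | racemic (E)-allylic alcohol corresponding to 20 (ring A carbonyl as CHOH) | OC(/C=C/c1ccc(Oc2cc(C(=O)/C=C/c3ccc(OCOC)cc3)c(OCOC)cc2OCOC)cc1)c1ccc(OCOC)cc1OCOC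
F5 | step 13 | 7-hydroxy-2-{4-[(7-hydroxy-2-(4-hydroxyphenyl)-4-oxochroman-6-yl)oxy]phenyl}chroman-4-one, diastereomer mixture | O=C1CC(c3ccc(Oc4cc5C(=O)CC(c6ccc(O)cc6)Oc5cc4O)cc3)Oc2cc(O)ccc21
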